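The target is the meso dimer: the two cyclohexanes are mirror images. Each ring's β-hydroxy ketone array, C2–OH cis to the acyl group on quaternary C1, is masked as a cis-fused β-lactone that is absent from the target. The key step closes both cyclohexanes at C1–C6 by alkylation of a β-lactone enolate with an iodopropyl arm held on the (Z)-alkylidene carbon C3; the four-membered ring forces cis fusion and so fixes C1 from C2. The precursor is an open-chain (Z,Z)-diene carrying two monocyclic β-lactones of opposite handedness, set by quinine- and quinidine-derived catalysts in turn. Prenyl sulfone anion then opens the lactones to the ketones.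

Key step: step 8

Locants: in each cyclohexane C1 is the quaternary carbon (methyl, acyl), C2 the carbinol carbon, C3 the alkylidene carbon and C4–C6 the ring methylenes.

Remark on the chemistry: the target is achiral (meso), one half being (1R,2S) and the other (1S,2R), so the route must join one half to its mirror image.

Assumption: O-trimethylsilylquinine is taken to give the (3R,4R)-lactone and O-trimethylsilylquinidine its mirror image. If the sense is the reverse, 11 forms as its enantiomer and steps 6 and 7 still converge on the same meso compound 13.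

Assumption: in steps 6 and 7 the reacting nucleophile is taken to be the catalyst-bound (Z)-ammonium enolate, formed by N-acylation of the alkaloid by 9 and deprotonation by iPr2NEt. Each catalyst therefore has its own enolate (10 or 12).

Step 1
Reactants: 1 methyl 2-[bis(2,2,2-trifluoroethoxy)phosphoryl]acetate; 2 1,3-diiodopropane
Product: 3 methyl 2-[bis(2,2,2-trifluoroethoxy)phosphoryl]-5-iodopentanoate (racemic)
Conditions: NaH (1.0 equiv), 2 (5 equiv), DMF, 0 °C to rt
Reagents that add atoms: none
Why: SN2 C-alkylation of the stabilised phosphonoacetate anion; one equivalent of base and excess diiodide should hold back dialkylation and cyclobutane formation.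

Step 2
Reactants: 4 2,5-dimethoxytetrahydrofuran (cis/trans mixture)
Product: 5 succinaldehyde
Conditions: H2O, 90 °C; distillation, used fresh
Reagents that add atoms: water (O)
Why: hydrolysis of the cyclic bis-acetal sets the dialdehyde free.

Step 3
Reactants: 5 succinaldehyde; 3 methyl 2-[bis(2,2,2-trifluoroethoxy)phosphoryl]-5-iodopentanoate (2.2 equiv)
Product: 6 dimethyl (2Z,6Z)-2,7-bis(3-iodopropyl)octa-2,6-dienedioate
Conditions: KN(SiMe3)2, 18-crown-6, THF, −78 °C
Reagents that add atoms: none
Why: two-directional Still–Gennari olefination; the trifluoroethyl phosphonate should place each chain CH2 cis to the ester, which is the alkene geometry of the target.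

Step 4
Reactants: 6 dimethyl (2Z,6Z)-2,7-bis(3-iodopropyl)octa-2,6-dienedioate
Product: 7 (2Z,6Z)-2,7-bis(3-iodopropyl)octa-2,6-diene-1,8-diol
Conditions: iBu2AlH, CH2Cl2, −78 °C; aqueous potassium sodium tartrate (KNaC4H4O6) work-up; used at once
Reagents that add atoms: none
Why: 1,2-reduction of both enoate esters at low temperature should leave the alkene geometry and the primary iodides untouched.

Step 5
Reactants: 7 (2Z,6Z)-2,7-bis(3-iodopropyl)octa-2,6-diene-1,8-diol
Product: 8 (2Z,6Z)-2,7-bis(3-iodopropyl)octa-2,6-dienedial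
Conditions: Dess–Martin periodinane, NaHCO3, CH2Cl2, 0 °C; used at once
Reagents that add atoms: none
Why: buffered Dess–Martin oxidation of the allylic alcohols is neutral and cold, so the sensitive (Z)-enal geometry should survive.

Step 6
Reactants: 8 (2Z,6Z)-2,7-bis(3-iodopropyl)octa-2,6-dienedial (3 equiv); 9 propionyl chloride (1 equiv)
Product: 11 (2Z,6Z)-10-iodo-2-(3-iodopropyl)-7-[(2R,3R)-3-methyl-4-oxooxetan-2-yl]deca-2,6-dienal, via quinine-bound ammonium enolate 10 (not isolated)
Conditions: O-trimethylsilylquinine (10 mol %), LiClO4, iPr2NEt, CH2Cl2/Et2O, −78 °C; 9 added slowly; excess 8 recovered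
Reagents that add atoms: none
Why: cinchona alkaloid–LiClO4 catalysed acyl halide–aldehyde cyclocondensation (formal [2+2]), in which enolate 10 adds to the lithium-activated aldehyde and the aldolate closes onto the acylammonium carbon to release the catalyst and the cis-β-lactone; the catalyst sets the carbinol carbon and the excess of dialdehyde limits reaction to one end.

Step 7
Reactants: 11 mono-β-lactone aldehyde; 9 propionyl chloride (3 equiv)
Product: 13 meso-(3R,4R,3'S,4'S)-4,4'-[(4Z,8Z)-1,12-diiodododeca-4,8-diene-4,9-diyl]bis(3-methyloxetan-2-one), via quinidine-bound ammonium enolate 12 (not isolated)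
Conditions: O-trimethylsilylquinidine (10 mol %), LiClO4, iPr2NEt, CH2Cl2/Et2O, −78 °C
Reagents that add atoms: none
Why: the same acyl halide–aldehyde cyclocondensation through the pseudo-enantiomeric enolate 12 sets the second carbinol carbon in the mirror-image sense, independently of the remote first lactone, so the bis-lactone is meso.

Step 8
Reactants: 13 meso bis-β-lactone
Product: 15 meso-(1R,6S,1'S,6'R,5Z,5'Z)-5,5'-(butane-1,4-diylidene)bis(1-methyl-7-oxabicyclo[4.2.0]octan-8-one), via dilithium bis-enolate 14 (not isolated)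
Conditions: 13 added slowly to LiN(iPr)2 (2.3 equiv), THF, −78 °C, 0.01 M; then DMPU, −78 to −40 °C
Reagents that add atoms: none
Why: Each lactone is deprotonated at its α-carbon to the planar enolate 14, which displaces the primary iodide of the arm on the neighbouring alkylidene carbon by SN2, making the C1–C6 bond and the quaternary carbon of each cyclohexane. The closest known reactions are the intermolecular C-alkylation of β-lactone enolates to α-quaternary β-lactones, the ring-closing alkylation of azetidinone enolates, and the cycloalkylation step of the methylenecyclohexane annulation, which has the same ring topology. Each six-membered ring closes in the 6-(enolexo)-exo-tet mode. The new quaternary stereocentre is controlled by the carbinol carbon already present: the arm is tethered to one face of the four-membered ring, so only cis fusion can form and the lactone oxygen ends cis to the lactone carbonyl, the future acyl group. The step needs C- over O-alkylation and ring closure over self-acylation or breakdown of the strained enolate; O-alkylation would need an eight-membered ring, and slow inverse addition at high dilution and low temperature with an iodide leaving group should secure the rest.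

Step 9
Reactants: 16 prenyl bromide (1-bromo-3-methylbut-2-ene); 17 sodium benzenesulfinate
Product: 18 (3-methylbut-2-en-1-yl) phenyl sulfone
Conditions: DMF, rt
Reagents that add atoms: none
Why: SN2 S-alkylation of the sulfinate at the primary allylic carbon gives the prenyl sulfone.

Step 10
Reactants: 15 meso bis(bicyclic β-lactone); 18 (3-methylbut-2-en-1-yl) phenyl sulfone (4.5 equiv)
Product: 20 meso bis(β-keto sulfone) diol (epimer mixture at the two sulfonyl-bearing carbons), via lithiated prenyl phenyl sulfone 19 (not isolated)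
Conditions: n-BuLi (4.4 equiv), THF, −78 °C; then 15, −78 to −40 °C; AcOH, −78 °C
Reagents that add atoms: none
Why: acylation of the α-sulfonyl carbanion at its α-carbon by the strained lactone (acyl–oxygen cleavage) frees the C2 hydroxyl with retention; a second equivalent of 19 deprotonates the acidic β-keto sulfone as it forms, which should protect the ketone from further addition and from retro-aldol cleavage until the quench.

Step 11
Reactants: 20 meso bis(β-keto sulfone) diol
Product: 21 1-[(1R,2S,3Z)-2-hydroxy-3-{4-[(1Z,2R,3S)-2-hydroxy-3-methyl-3-(4-methylpent-3-enoyl)cyclohexylidene]butylidene}-1-methylcyclohexyl]-4-methylpent-3-en-1-one (meso target)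
Conditions: SmI2, THF/MeOH, −78 °C; aqueous NH4Cl
Reagents that add atoms: none
Why: reductive desulfonylation of the β-keto sulfones by SmI2; cold protonation by methanol at the α-carbon should keep the trisubstituted double bond out of conjugation.

**Compound list**

1 | methyl 2-[bis(2,2,2-trifluoroethoxy)phosphoryl]acetate | COC(=O)CP(=O)(OCC(F)(F)F)OCC(F)(F)F | starting material
2 | 1,3-diiodopropane | ICCCI | starting material
3 | methyl 2-[bis(2,2,2-trifluoroethoxy)phosphoryl]-5-iodopentanoate (racemic) | COC(=O)C(CCCI)P(=O)(OCC(F)(F)F)OCC(F)(F)F | intermediate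
4 | 2,5-dimethoxytetrahydrofuran (cis/trans mixture) | COC1CCC(OC)O1 | starting material
5 | succinaldehyde | O=CCCC=O | intermediate
6 | dimethyl (2Z,6Z)-2,7-bis(3-iodopropyl)octa-2,6-dienedioate | COC(=O)/C(CCCI)=C\CC/C=C(/CCCI)C(=O)OC | intermediate
7 | (2Z,6Z)-2,7-bis(3-iodopropyl)octa-2,6-diene-1,8-diol | OC/C(CCCI)=C\CC/C=C(/CCCI)CO | intermediate
8 | (2Z,6Z)-2,7-bis(3-iodopropyl)octa-2,6-dienedial | O=C/C(CCCI)=C\CC/C=C(/CCCI)C=O | intermediate
9 | propionyl chloride | CCC(=O)Cl | starting material
10 | N-[(Z)-1-oxidoprop-1-enyl]-O-trimethylsilylquininium, the zwitterionic ammonium enolate of the quinine-derived catalyst (not isolated) | COC1=CC2=C(C=CN=C2C=C1)[C@H]([C@@H]3C[C@@H]4CC[N@@+]3(/C([O-])=C/C)C[C@@H]4C=C)O[Si](C)(C)C | intermediate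
11 | (2Z,6Z)-10-iodo-2-(3-iodopropyl)-7-[(2R,3R)-3-methyl-4-oxooxetan-2-yl]deca-2,6-dienal | O=C1[C@H](C)[C@@H](O1)/C(CCCI)=C\CC/C=C(/CCCI)C=O | intermediate
12 | N-[(Z)-1-oxidoprop-1-enyl]-O-trimethylsilylquinidinium, the zwitterionic ammonium enolate of the quinidine-derived catalyst (not isolated) | COC1=CC2=C(C=CN=C2C=C1)[C@@H]([C@H]3C[C@@H]4CC[N@@+]3(/C([O-])=C/C)C[C@@H]4C=C)O[Si](C)(C)C | intermediate
13 | meso-(3R,4R,3'S,4'S)-4,4'-[(4Z,8Z)-1,12-diiodododeca-4,8-diene-4,9-diyl]bis(3-methyloxetan-2-one) | O=C1[C@H](C)[C@@H](O1)/C(CCCI)=C\CC/C=C(/CCCI)[C@H]1OC(=O)[C@H]1C | intermediate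
14 | dilithium bis-enolate of 13 (not isolated) | [Li+].[Li+].[O-]C1=C(C)[C@@H](O1)/C(CCCI)=C\CC/C=C(/CCCI)[C@H]1OC([O-])=C1C | intermediate
15 | meso-(1R,6S,1'S,6'R,5Z,5'Z)-5,5'-(butane-1,4-diylidene)bis(1-methyl-7-oxabicyclo[4.2.0]octan-8-one) | O=C1[C@]2(C)CCC/C(=C/CC/C=C3/CCC[C@](C)(C4=O)[C@@H]3O4)[C@@H]2O1 | intermediate
16 | prenyl bromide (1-bromo-3-methylbut-2-ene) | CC(C)=CCBr | starting material
17 | sodium benzenesulfinate | [Na+].[O-]S(=O)c1ccccc1 | starting material
18 | (3-methylbut-2-en-1-yl) phenyl sulfone | CC(C)=CCS(=O)(=O)c1ccccc1 | intermediate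
19 | lithiated prenyl phenyl sulfone (not isolated) | [Li+].CC(C)=C[CH-]S(=O)(=O)c1ccccc1 | intermediate
20 | meso bis(β-keto sulfone) diol: the target with a phenylsulfonyl group on C2 of each 4-methylpent-3-enoyl chain (epimer mixture at those two carbons) | CC(C)=CC(C(=O)[C@]1(C)CCC/C(=C/CC/C=C2/CCC[C@](C)(C(=O)C(C=C(C)C)S(=O)(=O)c3ccccc3)[C@@H]2O)[C@@H]1O)S(=O)(=O)c1ccccc1 | intermediate
21 | 1-[(1R,2S,3Z)-2-hydroxy-3-{4-[(1Z,2R,3S)-2-hydroxy-3-methyl-3-(4-methylpent-3-enoyl)cyclohexylidene]butylidene}-1-methylcyclohexyl]-4-methylpent-3-en-1-one (meso) | CC(C)=CCC(=O)[C@]1(C)CCC/C(=C/CC/C=C2/CCC[C@](C)(C(=O)CC=C(C)C)[C@@H]2O)[C@@H]1O | target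

Total step count: 11. Longest linear sequence: 9 steps (steps 1, 3, 4, 5, 6, 7, 8, 10, 11).

**Steps most likely to fail**

Step 8. The strained lactone enolates may acylate unreacted lactone or fragment before the slower ring-closing SN2 takes place, or only one of the two rings may close. The fallback sets out from 13 and comes back at 15. K2CO3 in MeOH opens both lactones at the acyl carbon to the bis(β-hydroxy methyl ester) F1. Excess LiN(iPr)2 in THF/DMPU (−78 to −20 °C) then effects a Fráter–Seebach alkylation run intramolecularly: the lithium alkoxide–enolate chelate of each half places the ester cis to the oxygen as the iodide is displaced, which should give the bis(cis-2-hydroxy ester) F2. LiOH in aqueous dioxane with heating gives the bis(hydroxy acid) F3, and PhSO2Cl in pyridine at 0 °C closes both β-lactones with retention to 15.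

Step 6. The hindered, conjugated (Z)-enal may react too slowly in the ammonium-enolate aldol–lactonisation, the Z geometry may erode through reversible conjugate addition of the amine, or both ends may react with the same catalyst, which would lead to the chiral diastereomer. The fallback sets out from 8 and comes back at 13, replacing steps 6 and 7 by auxiliary-controlled aldol chemistry. (R)-4-Benzyl-3-propionyloxazolidin-2-one with Bu2BOTf and Et3N (CH2Cl2, −78 °C), used as the limiting reagent against excess 8, gives the mono syn-aldol adduct F4. The same Evans aldol with the (S)-imide on the remaining aldehyde gives the bis-adduct F5, whose two halves are mirror images. LiOH/H2O2 (THF/H2O, 0 °C) removes both auxiliaries to give the bis(syn-β-hydroxy acid) F6, and PhSO2Cl in pyridine lactonises it to 13.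

Step 10. The sulfonyl carbanion may attack the allylic C–O carbon (alkyl–oxygen cleavage, direct or with allylic shift) in place of the hindered acyl carbon, or the second lactone may not be acylated. The fallback sets out from 15 and comes back at 21, replacing steps 10 and 11. MeNH(OMe)·HCl with Me2AlCl (CH2Cl2, 0 °C) opens both lactones at the acyl carbon to the bis(Weinreb amide) diol F7. Et3SiOTf with 2,6-lutidine gives the bis(triethylsilyl ether) F8, and iBu2AlH (THF, −78 °C) reduces it to the dialdehyde F9. Prenylbarium chloride (from prenyl chloride, BaI2 and lithium biphenylide, THF, −78 °C) adds through its unsubstituted carbon to give the bis(homoallylic alcohol) F10 as a carbinol epimer mixture. Dess–Martin periodinane with NaHCO3 gives the bis(β,γ-unsaturated ketone) F11 without an enolate on the way, and HF·pyridine (THF, 0 °C) removes the silyl groups to give 21.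

Further compounds
F1 | step 8 | dimethyl (2R,3R,10S,11S,4Z,8Z)-3,10-dihydroxy-4,9-bis(3-iodopropyl)-2,11-dimethyldodeca-4,8-dienedioate (meso) | COC(=O)[C@H](C)[C@@H](O)/C(CCCI)=C\CC/C=C(/CCCI)[C@@H](O)[C@H](C)C(=O)OC
F2 | step 8 | meso bis(cis-2-hydroxy ester): dimethyl 3,3'-(butane-1,4-diylidene)bis(2-hydroxy-1-methylcyclohexane-1-carboxylate), (1R,2S,3Z) and (1'S,2'R,3'Z) | COC(=O)[C@]1(C)CCC/C(=C/CC/C=C2/CCC[C@](C)(C(=O)OC)[C@@H]2O)[C@@H]1O
F3 | step 8 | meso bis(hydroxy acid): 3,3'-(butane-1,4-diylidene)bis(2-hydroxy-1-methylcyclohexane-1-carboxylic acid), (1R,2S,3Z) and (1'S,2'R,3'Z) | OC(=O)[C@]1(C)CCC/C(=C/CC/C=C2/CCC[C@](C)(C(=O)O)[C@@H]2O)[C@@H]1O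
F4 | step 6 | mono syn-aldol adduct: (R)-4-benzyl-3-[(2R,3R)-3-hydroxy-2-methylacyl]oxazolidin-2-one carrying the (Z,Z)-diene chain and the free (Z)-enal | O=C1OC[C@@H](Cc2ccccc2)N1C(=O)[C@H](C)[C@@H](O)/C(CCCI)=C\CC/C=C(/CCCI)C=O
F5 | step 6 | bis syn-aldol adduct with the (R)-auxiliary on the (2R,3R) half and the (S)-auxiliary on the (2S,3S) half | O=C1OC[C@@H](Cc2ccccc2)N1C(=O)[C@H](C)[C@@H](O)/C(CCCI)=C\CC/C=C(/CCCI)[C@@H](O)[C@H](C)C(=O)N1[C@@H](Cc2ccccc2)COC1=O
F6 | step 6 | (2R,3R,10S,11S,4Z,8Z)-3,10-dihydroxy-4,9-bis(3-iodopropyl)-2,11-dimethyldodeca-4,8-dienedioic acid (meso) | OC(=O)[C@H](C)[C@@H](O)/C(CCCI)=C\CC/C=C(/CCCI)[C@@H](O)[C@H](C)C(=O)O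
F7 | step 10 | meso bis(N-methoxy-N-methylamide) diol: the target with each 4-methylpent-3-enoyl group replaced by C(=O)N(OMe)Me | CON(C)C(=O)[C@]1(C)CCC/C(=C/CC/C=C2/CCC[C@](C)(C(=O)N(C)OC)[C@@H]2O)[C@@H]1O
F8 | step 10 | bis(triethylsilyl ether) of F7 | CON(C)C(=O)[C@]1(C)CCC/C(=C/CC/C=C2/CCC[C@](C)(C(=O)N(C)OC)[C@@H]2O[Si](CC)(CC)CC)[C@@H]1O[Si](CC)(CC)CC
F9 | step 10 | meso dialdehyde: the bis(triethylsilyl ether) with a formyl group on each quaternary carbon | O=C[C@]1(C)CCC/C(=C/CC/C=C2/CCC[C@](C)(C=O)[C@@H]2O[Si](CC)(CC)CC)[C@@H]1O[Si](CC)(CC)CC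
F10 | step 10 | bis(1-hydroxy-4-methylpent-3-enyl) bis(triethylsilyl ether) (carbinol epimer mixture) | CC(C)=CCC(O)[C@]1(C)CCC/C(=C/CC/C=C2/CCC[C@](C)(C(O)CC=C(C)C)[C@@H]2O[Si](CC)(CC)CC)[C@@H]1O[Si](CC)(CC)CC
F11 | step 10 | bis(triethylsilyl ether) of the target | CC(C)=CCC(=O)[C@]1(C)CCC/C(=C/CC/C=C2/CCC[C@](C)(C(=O)CC=C(C)C)[C@@H]2O[Si](CC)(CC)CC)[C@@H]1O[Si](CC)(CC)CC
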